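Locants follow kaurane usage: ring A is C1, C2, C3, C4, C5, C10; C18 (methyl) and C19 (carboxyl) sit on C4, the carboxyl C6 on C5, the methyl C20 on C10; the bicycle holds C8 (bearing formyl C7), C9, C11, C12 (ketone), C13, C14, C15, C16 (=C17H2).

## The problem

The target is a 6,7-seco-kaurane-type keto aldehyde diacid. Ring A hangs by the single bond C9–C10 on a bicyclo[3.2.1]octane made of ring C (C8, C9, C11, C12, C13, C14) and ring D (C8, C14, C13, C16, C15); there is no ring B, so nothing cyclic relays stereochemistry between the two halves. There are six stereocentres: the quaternary C4, C5 and the quaternary C10 on ring A, with C19, C6 and C20 on one face and C9 on the other, and the quaternary C8, C9 and the bridgehead C13 in the bicycle. C8 fixes C13, because the C15–C16 bridge can only close cis, and a large group on C9 can steer a bond made at C8; the three ring-A centres are contiguous and can be set together. The relation of C9 to C10, across a rotating bond between a tertiary and a quaternary carbon, cannot be left to the substrate and needs an outside source of asymmetry; C9 also lies between two quaternary carbons, so bonds to it must be made by processes that tolerate crowding. The fragile functions are the neopentyl aldehyde, the exocyclic methylene β,γ to the C12 ketone (acid moves it into ring D), the 1,5-dicarbonyl array C7/C12 (base can cleave C8–C9 by retro-Michael reaction), the epimerisable C5–H and the cis-diacid; the two carboxyls sit on or between quaternary carbons and cannot be freed by saponification once aldehyde and ketone are present. What opens the structure is ring A: cis carboxyls on adjacent C4 (also methylated) and C5 are citraconic anhydride, and C10 (with C20 and C9), C1, C2, C3 are a diene whose crowded C10 terminus becomes usable when the carboxyl-level carbon C9 is tied through oxygen to C3, which is 3-methyl-2-pyrone.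

## Retrosynthesis

**25 from 24.** The last operation should only free the two carboxyls. The O–alkyl bonds of the bis[2-(trimethylsilyl)ethyl] ester 24 are cut by fluoride at silicon, four atoms away from the hindered carbonyls, without touching aldehyde, ketone or methylene. Methyl esters would need forcing saponification, tert-butyl esters acid, and benzyl or allyl esters collide with the hydrogenations earlier in the route. The skeleton is unchanged; what is asked is that these esters survive every step from step 4 on.

**24 from 23.** Ring D is opened at C13–C16. Cutting C15–C16 or C8–C15 inside the bicycle would leave the quaternary C8 to be built in a cage. The C13–C16 cut gives the monocyclic 23, in which C13 is the carbon terminus of a silyl enol ether and C16 the inner carbon of a propargyl group on C8. Closure of this pair leaves the C12 ketone and the exocyclic methylene directly, with one ring and one stereocentre fewer in the precursor. The enol ether must lie between C12 and C13, not between C11 and C12.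

**23 from 21 and 22.** The C8–C15 bond is cut: propargyl bromide 22 alkylates the aldehyde enolate of 21. This places the quaternary centre late and lets the large ring-A group on C9 choose the face. The alternative, carrying the propargyl group into the cycloaddition, would need the less stable geometry of a trisubstituted enal.

**21 from 18 and 20.** Ring C is cut at C9–C11 and C8–C14, a [4+2] between enal 18 (C8=C9) and the 2-silyloxydiene 20 (C11 to C14). The other pairing (C8–C9 and C13–C14) would leave the enol ether at C11=C12 and so point the later ring closure at the wrong α-carbon. The precursor 18 has no bicycle and no new stereocentre. The forward reaction must add the diene to the Re face of C9, which is asked of a chiral Lewis acid.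

**18 from 15 and 16; 15 from 14 from 13.** The C8=C9 alkene is cut by a two-carbon formyl olefination of aldehyde 15 with phosphonate 16. The aldehyde comes from acid 13 through alcohol 14, because a free acid is the one carboxyl function that a reducing agent can pick out beside two esters.

**13 from 12 from 11 from 10.** The C3 oxygen left by the lactone is removed as water: alcohol 11 is dehydrated to alkene 12 (only C2 has hydrogens to lose), and one hydrogenation saturates the ring and frees the C9 acid. For that, the lactone of 10 is opened as a benzyl ester. This is shorter than radical deoxygenation and marks C9 as different from C19 and C6.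

**10 from 8 from 7 from 6 from 5.** The two ester groups come from the anhydride: alcoholysis gives half-ester 7, whose free acid is the handle for resolution as salt 8, and the second ester follows. Resolving here, at the first acid of the route, wastes the least material. Hydrogenation of 5 to 6 comes first because it removes the alkene that lets 5 lose CO2.

**5 from 3 and 4.** The key cut breaks C3–C4 and C5–C10, giving 3-methyl-2-pyrone 3 and citraconic anhydride 4. No other pair of cuts in ring A removes three stereocentres and three carboxyl-level carbons at once. An open-chain diene would have to carry C9 as an inside substituent, which keeps it from the s-cis form; the lactone bridge removes that penalty. The forward reaction must be endo and must join the methyl-bearing C4 to the unsubstituted C3.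

**3 from 1 and 2.** The C10–C20 bond is cut: 3-bromo-2-pyrone 1 is methylated with tetramethylstannane 2 in one step.

## Roads not taken

**Alternative 1:** The cut is C13–C16, made together with the breaking of C12–C16: the bicyclo[3.2.1]octane is traced to a bicyclo[2.2.2]octane A1 with a xanthate on C13, a tertiary hydroxyl on C12 and the exocyclic alkene on C16. Forward, (Me3Si)3SiH generates the C13 radical, which adds to C16; the cyclopropylcarbinyl radical reopens at C12–C16 and the α-hydroxy radical at C12 is reduced, giving A2.
- Merits: bicyclo[2.2.2]octanes come from very predictable cycloadditions, and the shift is neutral and driven by the more stable radical. It needs neither a regiodefined enol ether nor a π-acid next to a C7 carbonyl, so on this count it is safer than step 16 of the chosen route.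
- Weak points: it answers only the ring C/D question. A1 must still be assembled on C9 with the C9–C10 relation solved, and its three handles cost several steps. After A2, the C12 alcohol and the C7 silyl ether must each be adjusted, and the methyl esters of A2 face the saponification problem.
- Comparison: the chosen plan reaches bicycle 24 from enal 18 in three steps and covers its less certain ring-D closure with a fallback.

**Alternative 2:** The cuts are C4–C19 and C10–C9, both at quaternary carbons. Forward, the bis(allyl β-keto ester) A3 with Pd2(dba)3 (zerovalent palladium) and a chiral phosphinooxazoline ligand loses two CO2 and gives the C2-symmetric diallyl ketone A4.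
- Merits: both quaternary centres are set with absolute control by a catalyst, with no resolution and no loss of half the material. In this respect it is clearly better than the chosen plan.
- Weak points: A4 holds C19 and C9 as allyl CH2 groups, so C19 must be cut down by two carbons and oxidised, and C9 must be turned into a branching point. The two allyl groups are equivalent by symmetry and must be told apart. C6 has to be introduced, with control at C5, at a ketone wedged between two quaternary carbons.
- Comparison: against the resolution, the chosen plan sets one cycloaddition that delivers C19, C6 and C9 at the carboxyl level, the C5–C6 bond in place and the three ring-A centres in the right relative configuration.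

**Alternative 3:** The cuts are C4–C5 and C9–C10. Forward, Mn(OAc)3 (trivalent manganese) oxidises the β-keto ester A5 to the C4 radical, which closes ring A 6-endo on C5; the C10 radical then closes ring B 6-exo on one β-carbon of the cyclohexadienone, giving A6.
- Merits: two rings and two C–C bonds form in one operation, and the C9–C10 relation is fixed inside a ring. This is exactly the relation that the chosen plan must impose with a chiral catalyst in step 14, so here alternative 3 is the stronger design. The 8-phenylmenthyl ester gives absolute control without resolution.
- Weak points: ring B is absent from the target, so C6–C7 must later be cleaved with different oxidation levels at its two ends. The C3 ketone is surplus, the second closure must choose between two diastereotopic enone arms, the auxiliary ester on the quaternary C4 is very hard to remove, and ring D is still to be built.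
- Comparison: the chosen plan never makes the C6–C7 bond and carries no surplus oxygen except the lactone oxygen on C3, removed in two steps; it pays for this with step 14.

Key step: step 2

Assumption: the sense of two chiral-recognition events (which diastereomeric salt crystallises in step 5; which antipode of the step 14 catalyst opens the C9 Re face) cannot be settled on paper; the enantiomer of 1-phenylethylamine (both are available) is chosen so that salt 8 crystallises. Step 14 is written with the (S)-proline-derived catalyst, and the mirror-image reagent, equally available, takes its place if the sense is found to be opposite.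

## Route

Step 1
Reactants: 1 3-bromo-2H-pyran-2-one; 2 tetramethylstannane
Product: 3 3-methyl-2H-pyran-2-one
Conditions: Pd(PPh3)4 (5 mol%, zerovalent palladium), CuI (10 mol%), DMF, 80 °C, sealed tube
Reagents that add atoms: none
Why: Stille coupling of an electron-poor vinylic bromide; the neutral conditions keep the base-sensitive pyrone ring closed; no stereocentre is formed.

Step 2
Reactants: 3 3-methyl-2H-pyran-2-one; 4 citraconic anhydride
Product: 5 racemic endo adduct, 4,7-dimethyl-3-oxo-2-oxabicyclo[2.2.2]oct-5-ene-7,8-dicarboxylic anhydride (anhydride ring syn to the C=C bridge, 7-methyl syn to the lactone bridge)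
Conditions: CH2Cl2 (2 M), 12 kbar, 30 °C
Reagents that add atoms: none
Why: A concerted, suprafacial [4π+2π] cycloaddition of the s-cis-locked diene of 3 (future C10, C1, C2, C3) with the alkene of 4, of the same type as the long-known additions of 2-pyrones to maleic anhydride that stop at the bridged lactone when run under pressure below the temperature of CO2 loss. Ring A closes as a six-membered carbocycle through one six-centre transition state in which both σ bonds (C3–C4 and C5–C10) form together; because C9 and C3 are already linked through oxygen, the product is a 2-oxabicyclo[2.2.2]octenone. C4 and C5 keep the cis relation of the dienophile because addition to 4 is suprafacial. C10 and C3 are the two bridgeheads, so their relative configuration is fixed by the bicycle. The relation of the C4/C5 pair to C10 comes from endo approach: the anhydride lies under the diene, so C19 and C6 end syn to the new C1=C2 bridge, anti to the C9–O bridge and therefore cis to the C10 methyl. The step needs endo selectivity and the regiochemistry that joins methyl-bearing C4 to unsubstituted C3; the first rests on secondary overlap of the anhydride carbonyls with the diene, the second on the steric cost of joining the two fully substituted carbons C4 and C10 in the other orientation. Pressure speeds the addition through its negative activation volume without the heat that would expel CO2. The adduct is racemic; absolute configuration enters in step 5.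

Step 3
Reactants: 5 racemic endo adduct
Product: 6 racemic saturated adduct, 4,7-dimethyl-3-oxo-2-oxabicyclo[2.2.2]octane-7,8-dicarboxylic anhydride
Conditions: H2 (1 atm), Rh/Al2O3 (5 wt% rhodium metal), EtOAc, rt
Reagents that add atoms: none
Why: Heterogeneous hydrogenation of a strained cis-disubstituted alkene; it removes the double bond that allows retro-[4+2] loss of CO2, and rhodium is chosen because it is less prone than palladium to cleave the allylic C3–O bond; no stereocentre changes.

Step 4
Reactants: 6 racemic saturated adduct
Product: 7 racemic half-ester, lactone intact, C6 carboxyl as 2-(trimethylsilyl)ethyl ester, C19 carboxyl free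
Conditions: Me3SiCH2CH2OH (2 equiv), DMAP (10 mol%), toluene, 60 °C
Reagents that add atoms: 2-(trimethylsilyl)ethanol, C[Si](C)(C)CCO
Why: DMAP-catalysed alcoholysis of a cyclic anhydride, expected at the C6 carbonyl (α-carbon is CH) rather than the C19 carbonyl (α-carbon quaternary); the lactone is much less electrophilic and stays closed, and any regioisomeric half-ester would converge to 10 in step 6.

Step 5
Reactants: 7 racemic half-ester
Product: 8 1-phenylethylammonium salt of the half-ester enantiomer with ring-A configuration as in the target
Conditions: PhCH(CH3)NH2 (1 equiv; single enantiomer, chosen to crystallise with acid 9), acetone, warm then 4 °C; recrystallise to constant rotation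
Reagents that add atoms: 1-phenylethylamine, CC(N)c1ccccc1
Why: Classical resolution by fractional crystallisation of diastereomeric ammonium carboxylates; this sets the absolute configuration of C4, C5 and C10, and the ammonium ion is not nucleophilic towards the lactone.

Step 6
Reactants: 8 ammonium salt
Product: 10 bis[2-(trimethylsilyl)ethyl] ester of the saturated lactone diacid (C19 and C6 esters, lactone intact), via resolved acid 9 (not isolated)
Conditions: 1 M HCl/EtOAc partition; then Me3SiCH2CH2OH, PPh3, DIAD, THF, 0 °C → rt
Reagents that add atoms: 2-(trimethylsilyl)ethanol, C[Si](C)(C)CCO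
Why: Mitsunobu esterification; the carboxylate attacks the activated primary carbon of the alcohol, so crowding at the C19 carbonyl does not matter; no stereocentre is touched.

Step 7
Reactants: 10 bis-ester lactone
Product: 11 hydroxy triester: benzyl ester at C9, 2-(trimethylsilyl)ethyl esters at C19 and C6, hydroxyl on C3 cis to the C9 ester
Conditions: BnOH (5 equiv), NaH (0.2 equiv), THF, 0 °C → rt; AcOH
Reagents that add atoms: benzyl alcohol, OCc1ccccc1
Why: Alkoxide-catalysed lactone alcoholysis (transesterification), driven by relief of the boat strain of the bridged δ-lactone; the hindered silylethyl esters do not exchange, and C9 now carries the only ester that hydrogenolysis removes.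

Step 8
Reactants: 11 hydroxy triester
Product: 12 cyclohexene triester (C2=C3 alkene)
Conditions: Ph2S[OC(CF3)2Ph]2 (Martin sulfurane, 1.5 equiv), CH2Cl2, 0 °C → rt
Reagents that add atoms: none
Why: Martin sulfurane dehydration of a secondary alcohol by anti elimination from the chair with axial C3–O; only C2 carries β-hydrogens, since C4 is quaternary, so one alkene can form, and the now superfluous C3 stereocentre is erased.

Step 9
Reactants: 12 cyclohexene triester
Product: 13 ring-A acid: C9 carboxylic acid on C10, 2-(trimethylsilyl)ethyl esters at C19 and C6
Conditions: H2 (1 atm), Pd/C (10 wt% palladium metal), EtOAc, rt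
Reagents that add atoms: none
Why: One hydrogenation saturates the disubstituted alkene and cleaves the benzyl ester by hydrogenolysis; silylethyl esters are inert; no stereocentre is formed.

Step 10
Reactants: 13 ring-A acid
Product: 14 ring-A primary alcohol (C9 as CH2OH)
Conditions: BH3·SMe2, THF, 0 °C → rt; H2O
Reagents that add atoms: none
Why: Borane reduces a carboxylic acid through its acyloxyborane far faster than it reduces esters, so C9 alone is reduced.

Step 11
Reactants: 14 ring-A primary alcohol
Product: 15 ring-A aldehyde (C9 as CHO on the quaternary C10)
Conditions: Dess–Martin periodinane, CH2Cl2, rt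
Reagents that add atoms: none
Why: Dess–Martin oxidation of a neopentyl primary alcohol; the aldehyde has no α-hydrogen and cannot epimerise or over-oxidise under these conditions.

Step 12
Reactants: 15 ring-A aldehyde; 16 diethyl [(E)-2-(cyclohexylamino)ethenyl]phosphonate
Product: 18 (E)-enal (C7 formyl, C8=C9, C9 on C10), via unsaturated N-cyclohexylimine 17 (not isolated)
Conditions: NaH, THF, 0 → 40 °C; then aq. oxalic acid, rt
Reagents that add atoms: water, O
Why: Horner–Wadsworth–Emmons formyl olefination with a metallated phosphonate enamine, reactive enough for a neopentyl aldehyde and E-selective; the unsaturated imine cannot react a second time and is hydrolysed to the enal on work-up.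

Step 13
Reactants: 19 but-3-en-2-one
Product: 20 2-[tri(propan-2-yl)silyloxy]buta-1,3-diene
Conditions: i-Pr3SiOTf, Et3N, Et2O, 0 °C
Reagents that add atoms: triisopropylsilyl trifluoromethanesulfonate, CC(C)[Si](OS(=O)(=O)C(F)(F)F)(C(C)C)C(C)C
Why: Soft enolisation and O-silylation of a methyl ketone with a silyl triflate and an amine base, the standard route to 2-silyloxydienes.

Step 14
Reactants: 18 (E)-enal; 20 2-silyloxydiene
Product: 21 cyclohexene adduct: C12=C13 silyl enol ether, C8 formyl trans to the ring-A group on C9
Conditions: (S)-tetrahydro-1-(2-methylphenyl)-3,3-diphenyl-1H,3H-pyrrolo[1,2-c][1,3,2]oxazaborole (20 mol%), HN(SO2CF3)2 (18 mol%), CH2Cl2, −78 → −40 °C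
Reagents that add atoms: none
Why: Diels–Alder reaction of an enal with a 2-silyloxydiene under a protonated chiral oxazaborolidine Lewis acid; the nucleophilic CH2 terminus of the diene (C11) bonds to the β-carbon C9 and C14 to C8, which leaves the enol ether at C12=C13. C9 is set by the catalyst, which should shield one face of the bound s-trans enal so that the diene adds to the C9 Re face; C8 follows as trans from suprafacial addition to the E-alkene and is reset in step 15.

Step 15
Reactants: 21 cyclohexene adduct; 22 3-bromoprop-1-yne
Product: 23 propargylated aldehyde: quaternary C8 with formyl cis and prop-2-ynyl trans to the ring-A group on C9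
Conditions: KOtBu, THF, −40 °C; then 22, −40 → 0 °C
Reagents that add atoms: none
Why: C-alkylation of the potassium enolate of an α-branched aldehyde with a propargylic bromide; allylic strain turns the ring-A group on C9 axial so that it covers one face of the exocyclic enolate, and the electrophile enters anti to it, which sets C8; the silyl enol ether and the hindered esters are inert to the base.

Step 16
Reactants: 23 propargylated aldehyde
Product: 24 bis[2-(trimethylsilyl)ethyl] ester of the target
Conditions: AuCl(PPh3) (5 mol%), AgBF4 (5 mol%), CH2Cl2/MeOH 10:1, rt
Reagents that add atoms: none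
Why: Monovalent-gold-catalysed 5-exo-dig addition of a silyl enol ether to a terminal alkyne (a Conia-ene-type carbocyclisation known to give bicyclo[3.2.1]octanones with an exocyclic methylene); C13 attacks C16, methanol takes the silyl group and protonates the vinyl–gold bond. C13 is set by C8, because the bridge can only form on the face that carries the propargyl group.

Step 17
Reactants: 24 bis-ester of the target
Product: 25 (1R,2S,3S)-3-[(1R,2S,5R)-1-formyl-6-methylidene-4-oxobicyclo[3.2.1]octan-2-yl]-1,3-dimethylcyclohexane-1,2-dicarboxylic acid
Conditions: [(Me2N)3S][Me3SiF2] (TASF, 3 equiv), DMF, 0 °C → rt; then aq. HCl to pH 3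
Reagents that add atoms: none
Why: Fluoride attacks silicon and each ester fragments to carboxylate, ethene and Me3SiF; the reaction takes place away from the crowded carbonyls under nearly neutral conditions that spare the non-enolisable aldehyde, the ketone and the exocyclic alkene.

## Compound list

1 | 3-bromo-2H-pyran-2-one | O=C1OC=CC=C1Br | starting material
2 | tetramethylstannane | C[Sn](C)(C)C | starting material
3 | 3-methyl-2H-pyran-2-one | CC1=CC=COC1=O | intermediate
4 | citraconic anhydride (3-methylfuran-2,5-dione) | CC1=CC(=O)OC1=O | starting material
5 | endo adduct, 4,7-dimethyl-3-oxo-2-oxabicyclo[2.2.2]oct-5-ene-7,8-dicarboxylic anhydride; racemic, the enantiomer carried on is drawn | O=C2[C@]1(C)C=C[C@H](O2)[C@@](C)(C(=O)OC3=O)[C@H]13 | intermediate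
6 | 4,7-dimethyl-3-oxo-2-oxabicyclo[2.2.2]octane-7,8-dicarboxylic anhydride; racemic, the enantiomer carried on is drawn | O=C2[C@]1(C)CC[C@H](O2)[C@@](C)(C(=O)OC3=O)[C@H]13 | intermediate
7 | 4,7-dimethyl-3-oxo-8-{[2-(trimethylsilyl)ethoxy]carbonyl}-2-oxabicyclo[2.2.2]octane-7-carboxylic acid; racemic, the enantiomer carried on is drawn | O=C2[C@]1(C)CC[C@H](O2)[C@@](C)(C(=O)O)[C@H]1C(=O)OCC[Si](C)(C)C | intermediate
8 | 1-phenylethylammonium salt of the drawn enantiomer of 7; hand of the amine not drawn here or in step 5 | O=C2[C@]1(C)CC[C@H](O2)[C@@](C)(C(=O)[O-])[C@H]1C(=O)OCC[Si](C)(C)C.CC([NH3+])c1ccccc1 | intermediate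
9 | resolved half-ester acid (single enantiomer of 7) | O=C2[C@]1(C)CC[C@H](O2)[C@@](C)(C(=O)O)[C@H]1C(=O)OCC[Si](C)(C)C | intermediate
10 | bis[2-(trimethylsilyl)ethyl] 4,7-dimethyl-3-oxo-2-oxabicyclo[2.2.2]octane-7,8-dicarboxylate (single enantiomer) | O=C2[C@]1(C)CC[C@H](O2)[C@@](C)(C(=O)OCC[Si](C)(C)C)[C@H]1C(=O)OCC[Si](C)(C)C | intermediate
11 | 1-benzyl 2,3-bis[2-(trimethylsilyl)ethyl] 4-hydroxy-1,3-dimethylcyclohexane-1,2,3-tricarboxylate; the 2- and 3-ester groups and the 1-methyl on one face, the benzyl ester and the hydroxyl on the other | O=C(OCc1ccccc1)[C@]1(C)CC[C@H](O)[C@@](C)(C(=O)OCC[Si](C)(C)C)[C@H]1C(=O)OCC[Si](C)(C)C | intermediate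
12 | 1-benzyl 2,3-bis[2-(trimethylsilyl)ethyl] 1,3-dimethylcyclohex-4-ene-1,2,3-tricarboxylate, ring configuration as in 11 | O=C(OCc1ccccc1)[C@]1(C)CC=C[C@@](C)(C(=O)OCC[Si](C)(C)C)[C@H]1C(=O)OCC[Si](C)(C)C | intermediate
13 | 1,3-dimethyl-2,3-bis{[2-(trimethylsilyl)ethoxy]carbonyl}cyclohexane-1-carboxylic acid; the two ester groups cis to each other and to the 1-methyl, trans to the free acid | O=C(O)[C@]1(C)CCC[C@@](C)(C(=O)OCC[Si](C)(C)C)[C@H]1C(=O)OCC[Si](C)(C)C | intermediate
14 | bis[2-(trimethylsilyl)ethyl] 3-(hydroxymethyl)-1,3-dimethylcyclohexane-1,2-dicarboxylate; ester groups cis to each other and to the 3-methyl | OC[C@]1(C)CCC[C@@](C)(C(=O)OCC[Si](C)(C)C)[C@H]1C(=O)OCC[Si](C)(C)C | intermediate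
15 | bis[2-(trimethylsilyl)ethyl] 3-formyl-1,3-dimethylcyclohexane-1,2-dicarboxylate, configuration as in 14 | O=C[C@]1(C)CCC[C@@](C)(C(=O)OCC[Si](C)(C)C)[C@H]1C(=O)OCC[Si](C)(C)C | intermediate
16 | diethyl [(E)-2-(cyclohexylamino)ethenyl]phosphonate | CCOP(=O)(OCC)/C=C/NC1CCCCC1 | starting material
17 | N-cyclohexylimine of enal 18 | C1CCCCC1/N=C/C=C/[C@]1(C)CCC[C@@](C)(C(=O)OCC[Si](C)(C)C)[C@H]1C(=O)OCC[Si](C)(C)C | intermediate
18 | bis[2-(trimethylsilyl)ethyl] 1,3-dimethyl-3-[(E)-3-oxoprop-1-en-1-yl]cyclohexane-1,2-dicarboxylate, ring configuration as in 14 | O=C/C=C/[C@]1(C)CCC[C@@](C)(C(=O)OCC[Si](C)(C)C)[C@H]1C(=O)OCC[Si](C)(C)C | intermediate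
19 | but-3-en-2-one | CC(=O)C=C | starting material
20 | 2-[tri(propan-2-yl)silyloxy]buta-1,3-diene | C=CC(=C)O[Si](C(C)C)(C(C)C)C(C)C | intermediate
21 | bis[2-(trimethylsilyl)ethyl] 3-{trans-6-formyl-3-[tri(propan-2-yl)silyloxy]cyclohex-3-en-1-yl}-1,3-dimethylcyclohexane-1,2-dicarboxylate; C9 configured as in the target | O=C[C@@H]1CC=C(O[Si](C(C)C)(C(C)C)C(C)C)C[C@H]1[C@]1(C)CCC[C@@](C)(C(=O)OCC[Si](C)(C)C)[C@H]1C(=O)OCC[Si](C)(C)C | intermediate
22 | 3-bromoprop-1-yne | BrCC#C | starting material
23 | bis[2-(trimethylsilyl)ethyl] 3-{6-formyl-6-(prop-2-yn-1-yl)-3-[tri(propan-2-yl)silyloxy]cyclohex-3-en-1-yl}-1,3-dimethylcyclohexane-1,2-dicarboxylate; formyl cis and propynyl trans to the ring-A group | O=C[C@@]1(CC#C)CC=C(O[Si](C(C)C)(C(C)C)C(C)C)C[C@H]1[C@]1(C)CCC[C@@](C)(C(=O)OCC[Si](C)(C)C)[C@H]1C(=O)OCC[Si](C)(C)C | intermediate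
24 | bis[2-(trimethylsilyl)ethyl] ester of 25 | C=C1C[C@]2(C=O)C[C@H]1C(=O)C[C@H]2[C@]1(C)CCC[C@@](C)(C(=O)OCC[Si](C)(C)C)[C@H]1C(=O)OCC[Si](C)(C)C | intermediate
25 | (1R,2S,3S)-3-[(1R,2S,5R)-1-formyl-6-methylidene-4-oxobicyclo[3.2.1]octan-2-yl]-1,3-dimethylcyclohexane-1,2-dicarboxylic acid | C=C1C[C@]2(C=O)C[C@H]1C(=O)C[C@H]2[C@]1(C)CCC[C@@](C)(C(=O)O)[C@H]1C(=O)O | target

## Step count and least certain steps

Total: 17 steps. Longest linear sequence: 16 steps (steps 1 to 12 and 14 to 17); step 13 is a one-step branch.

**Step 2 (key step).** Both partners are electron-poor, so the addition may be slow; if it is pushed by heat, adduct 5 can lose CO2, and the endo and regiochemical preferences may be incomplete. Fallback: use bromine as a removable activating group on the diene. Starting from 2 and 4, 3,5-dibromo-2H-pyran-2-one F1 is methylated at C3 by Stille coupling with 2 to give 5-bromo-3-methyl-2H-pyran-2-one F2. Bromopyrones of this kind add to electron-poor alkenes more readily and give more stable bridged adducts. Cycloaddition of F2 with 4 gives the bromo adduct F3, and Bu3SnH/AIBN removes the vinylic bromine; the route is rejoined at 5.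

**Step 14.** The β-carbon C9 is neopentyl-like, so the cycloaddition may be slow enough for the acid catalyst to destroy the diene, and the bias of C10 may oppose the catalyst and lower facial selectivity. Fallback: reverse the roles of the partners. Starting from 15, a Horner–Wadsworth–Emmons reaction with dimethyl (2-oxopropyl)phosphonate gives the (E)-enone F4, and silylation gives the 1-substituted 3-silyloxydiene F5. Its cycloaddition under the same class of catalyst with 2-methylidenepent-4-ynal F6, an α-substituted acrolein, which is the best substrate class for such catalysts, gives the endo adduct F7, in which C8 already carries formyl and propynyl groups. F7 has its enol ether at C11=C12, so it is hydrolysed to the keto aldehyde F8 and re-silylated with the bulky silyl triflate and Et3N towards the less hindered C13; the route is rejoined at 23, and steps 14 and 15 are bypassed.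

**Step 15.** O-alkylation of the aldehyde enolate, or reversible attack of the enolate on the C6 ester, may compete with C-alkylation at a carbon that becomes quaternary next to C9. Fallback: use an allyl group and a different ring closure. Starting from 21, allyl bromide and KOtBu give the C-allyl aldehyde F9. Any O-allyl dienol ether F10 is converted into F9 by thermal Claisen rearrangement, which delivers the allyl group to the same face, anti to the ring-A group. Oxidative cycloalkenylation of the silyl enol ether of F9 with Pd(OAc)2 (divalent palladium) in DMSO (5-exo insertion, then β-hydride elimination to the exocyclic alkene) rejoins the route at 24.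

**Step 16.** The substrate is a 4-alkynal, so the aldehyde oxygen, with methanol, may capture the gold-activated alkyne as a cyclic acetal; protodesilylation of the enol ether would also lose the regiochemistry. Fallback: close ring D by a radical. Starting from 23, N-iodosuccinimide converts the enol ether regiospecifically into the α-iodo ketone F11. Et3B/O2 starts an atom-transfer 5-exo-dig cyclisation of the C13 radical onto the alkyne, giving the vinyl iodide F12. Bu3SnH with catalytic Pd(PPh3)4 (zerovalent palladium) removes the iodine; the route is rejoined at 24.

**Step 5.** The diastereomeric salts may fail to separate by crystallisation. Fallback: separate the enantiomers of 7 by preparative chromatography on a chiral stationary phase and take the correct enantiomer, which is 9, into step 6; no new compound is made (F0).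

## Further compounds

F1 | step 2 | 3,5-dibromo-2H-pyran-2-one | O=C1OC=C(Br)C=C1Br
F2 | step 2 | 5-bromo-3-methyl-2H-pyran-2-one | CC1=CC(Br)=COC1=O
F3 | step 2 | 6-bromo derivative of adduct 5 (bromine on the alkene carbon next to the oxygen-bearing bridgehead), racemic | O=C2[C@]1(C)C=C(Br)[C@H](O2)[C@@](C)(C(=O)OC3=O)[C@H]13
F4 | step 14 | bis[2-(trimethylsilyl)ethyl] 1,3-dimethyl-3-[(E)-3-oxobut-1-en-1-yl]cyclohexane-1,2-dicarboxylate | CC(=O)/C=C/[C@]1(C)CCC[C@@](C)(C(=O)OCC[Si](C)(C)C)[C@H]1C(=O)OCC[Si](C)(C)C
F5 | step 14 | bis[2-(trimethylsilyl)ethyl] 1,3-dimethyl-3-{(E)-3-[tri(propan-2-yl)silyloxy]buta-1,3-dien-1-yl}cyclohexane-1,2-dicarboxylate | C=C(O[Si](C(C)C)(C(C)C)C(C)C)/C=C/[C@]1(C)CCC[C@@](C)(C(=O)OCC[Si](C)(C)C)[C@H]1C(=O)OCC[Si](C)(C)C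
F6 | step 14 | 2-methylidenepent-4-ynal | C=C(CC#C)C=O
F7 | step 14 | regioisomer of 23 with the silyl enol ether at C11=C12 | O=C[C@@]1(CC#C)CCC(O[Si](C(C)C)(C(C)C)C(C)C)=C[C@H]1[C@]1(C)CCC[C@@](C)(C(=O)OCC[Si](C)(C)C)[C@H]1C(=O)OCC[Si](C)(C)C
F8 | step 14 | keto aldehyde from hydrolysis of F7 (C12 ketone, C8 formyl and propynyl) | O=C[C@@]1(CC#C)CCC(=O)C[C@H]1[C@]1(C)CCC[C@@](C)(C(=O)OCC[Si](C)(C)C)[C@H]1C(=O)OCC[Si](C)(C)C
F9 | step 15 | allyl analogue of 23 (prop-2-en-1-yl on C8 in place of prop-2-yn-1-yl) | O=C[C@@]1(CC=C)CC=C(O[Si](C(C)C)(C(C)C)C(C)C)C[C@H]1[C@]1(C)CCC[C@@](C)(C(=O)OCC[Si](C)(C)C)[C@H]1C(=O)OCC[Si](C)(C)C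
F10 | step 15 | O-allyl dienol ether of 21 | C=CCOC=C1CC=C(O[Si](C(C)C)(C(C)C)C(C)C)C[C@H]1[C@]1(C)CCC[C@@](C)(C(=O)OCC[Si](C)(C)C)[C@H]1C(=O)OCC[Si](C)(C)C
F11 | step 16 | α-iodo ketone from 23 (iodine on C13, C12 ketone) | O=C[C@@]1(CC#C)CC(I)C(=O)C[C@H]1[C@]1(C)CCC[C@@](C)(C(=O)OCC[Si](C)(C)C)[C@H]1C(=O)OCC[Si](C)(C)C
F12 | step 16 | 17-iodo derivative of 24 (exocyclic iodomethylidene) | IC=C1C[C@]2(C=O)C[C@H]1C(=O)C[C@H]2[C@]1(C)CCC[C@@](C)(C(=O)OCC[Si](C)(C)C)[C@H]1C(=O)OCC[Si](C)(C)C
F0 | step 5 | none | none
A1 | alternative 1 | bicyclo[2.2.2]octane xanthate with C12 tertiary alcohol and C16 exocyclic alkene | C=C1C[C@]2(CO[Si](C)(C)C(C)(C)C)CC(OC(=S)SC)[C@@]1(O)C[C@H]2[C@]1(C)CCC[C@@](C)(C(=O)OC)[C@H]1C(=O)OC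
A2 | alternative 1 | bicyclo[3.2.1]octane with C12 carbinol | C=C1C[C@]2(CO[Si](C)(C)C(C)(C)C)C[C@H]1[C@@H](O)C[C@H]2[C@]1(C)CCC[C@@](C)(C(=O)OC)[C@H]1C(=O)OC
A3 | alternative 2 | diallyl 1,3-dimethyl-2-oxocyclohexane-1,3-dicarboxylate | C=CCOC(=O)C1(C)CCCC(C)(C(=O)OCC=C)C1=O
A4 | alternative 2 | (2S,6S)-2,6-diallyl-2,6-dimethylcyclohexanone | C=CC[C@]1(C)CCC[C@@](C)(CC=C)C1=O
A5 | alternative 3 | open-chain β-keto 8-phenylmenthyl ester carrying the 4,4-disubstituted cyclohexadienone | COC(=O)CC1(C=CC(=O)C=C1)C(=O)C/C=C(\C)CCC(=O)C(C)C(=O)O[C@H]1C[C@@H](C)CC[C@@H]1C(C)(C)c1ccccc1
A6 | alternative 3 | tricyclic enone with rings A and B and the ring C enone | COC(=O)C[C@]2(C3=O)C=CC(=O)C[C@H]2[C@]1(C)CCC(=O)[C@@](C)(C(=O)O[C@H]4C[C@@H](C)CC[C@@H]4C(C)(C)c4ccccc4)[C@H]1C3
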